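Ring A is a hexasubstituted benzene in which oxygen-bearing carbons (C5, C7, C8a) alternate with carbon-bearing ones (C4a, C6, C8), the pattern a vinylketene–ynol ether benzannulation produces. The route therefore cuts ring A at C8–C8a and C6–C7. Heating 2-prenyl-3-silyloxycyclobutenone 8 with prenyl silyloxyalkyne 5 should give, in one operation, a 2,4-diprenylphloroglucinol (13) whose single free hydroxyl (future O1) sits beside the only ring C–H (future C4a). Both partners derive from one ynolate: 5 by O-silylation, 8 from 5 and ketene. Ortho-formylation at C4a, aldol union with the ring B ketone, oxidation, acid cyclodehydration and desilylation then complete ring C.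

Key step: step 4

Remark: the target has no stereocentre, so "single enantiomer" is read as the constitution given; the stereocentres of intermediates 10, 19, 20 and 21 are racemic and are destroyed before the end. Abbreviations: prenyl = 3-methylbut-2-en-1-yl, TIPS = triisopropylsilyl, MOM = methoxymethyl.

Step 1
Reactants: 1 4-methylpent-3-enoic acid
Product: 2 ethyl 4-methylpent-3-enoate
Conditions: EtI, K2CO3, DMF, rt
Reagents that add atoms: iodoethane, CCI
Why: Carboxylate O-alkylation (SN2) forms the ester without acid, which avoids the lactonisation and double-bond migration to which this β,γ-unsaturated acid is prone under Fischer conditions.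

Step 2
Reactants: 2 ethyl 4-methylpent-3-enoate
Product: 5 5-methyl-1-(triisopropylsilyloxy)hex-4-en-1-yne, via lithium dibromoenolate 3 (not isolated), via lithium ynolate 4 (not isolated)
Conditions: CH2Br2, LiTMP, THF, −78 °C, then 2; LiHMDS; n-BuLi, −78 °C → rt; i-Pr3SiCl, 0 °C
Reagents that add atoms: dibromomethane, BrCBr; chlorotriisopropylsilane, CC(C)[Si](Cl)(C(C)C)C(C)C
Why: Kowalski ester homologation: LiCHBr2 adds to the ester, the adduct collapses to the dibromoketone enolate, Br/Li exchange triggers a carbenoid 1,2-shift to the ynolate, and the bulky silyl chloride traps it on oxygen.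

Step 3
Reactants: 5 5-methyl-1-(triisopropylsilyloxy)hex-4-en-1-yne; 6 acetone
Product: 8 2-(3-methylbut-2-en-1-yl)-3-(triisopropylsilyloxy)cyclobut-2-en-1-one, via ketene 7 (not isolated)
Conditions: acetone, ketene lamp (hot filament, ca. 750 °C); gas stream into 5, CH2Cl2, 0 °C
Reagents that add atoms: none
Why: Thermal [2+2] cycloaddition of ketene to an ynol ether is the standard entry to 3-oxycyclobutenones; the electrophilic ketene carbonyl carbon bonds to the nucleophilic prenyl-bearing alkyne carbon, which puts prenyl on C2 and the silyloxy group on C3, and the isolated prenyl alkene is inert to ketene.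

Step 4
Reactants: 8 2-(3-methylbut-2-en-1-yl)-3-(triisopropylsilyloxy)cyclobut-2-en-1-one; 5 5-methyl-1-(triisopropylsilyloxy)hex-4-en-1-yne
Product: 13 2,4-bis(3-methylbut-2-en-1-yl)-3,5-bis(triisopropylsilyloxy)phenol, via vinylketene 9 (not isolated), via alkenylcyclobutenone 10 (not isolated), via dienylketene 11 (not isolated), via cyclohexadienone 12 (not isolated)
Conditions: PhMe (degassed), 80 °C, then 110 °C
Reagents that add atoms: none
Why: Danheiser benzannulation: on heating, 8 opens by four-electron electrocyclic ring opening to vinylketene 9, which adds to silyloxyalkyne 5 in a ketene–alkyne [2+2] cycloaddition that forms C8–C8a and C6–C7 and gives alkenylcyclobutenone 10. A second four-electron ring opening of 10 gives dienylketene 11, whose six-electron (disrotatory) electrocyclisation joins C4a to C8a and so closes the six-membered ring A; tautomerisation of cyclohexadienone 12 should then deliver the phenol. The closest known reaction type is the thermal benzannulation of cyclobutenones with silyloxy- or alkoxyalkynes to resorcinol monoethers, run here with a 3-silyloxycyclobutenone so that a phloroglucinol results. No stereocentre survives: the quaternary centre of 10 is racemic and vanishes on ring opening, and a dienylketene of the wrong double-bond geometry can return to 10 because that opening is reversible. The one selectivity needed is the regiochemistry of the [2+2] union, and the polarisation of both partners secures it: the electrophilic ketene carbonyl carbon (future C8a) bonds to the alkyne carbon β to oxygen (future C8). Chemoselectivity for the ynol ether over the two trisubstituted alkenes follows from the much higher nucleophilicity of the oxygen-substituted triple bond.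

Step 5
Reactants: 13 2,4-bis(3-methylbut-2-en-1-yl)-3,5-bis(triisopropylsilyloxy)phenol
Product: 14 2-hydroxy-3,5-bis(3-methylbut-2-en-1-yl)-4,6-bis(triisopropylsilyloxy)benzaldehyde
Conditions: MgCl2, Et3N, (CH2O)n, MeCN, reflux
Reagents that add atoms: formaldehyde (as paraformaldehyde), C=O
Why: Casnati–Skattebøl ortho-formylation: the magnesium phenoxide delivers formaldehyde to the only free ortho carbon (C4a) and a second formaldehyde oxidises the hydroxymethyl intermediate by hydride transfer, under conditions neither strongly acidic nor strongly basic, so the prenyl groups and aryl silyl ethers should survive.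

Step 6
Reactants: 14 2-hydroxy-3,5-bis(3-methylbut-2-en-1-yl)-4,6-bis(triisopropylsilyloxy)benzaldehyde
Product: 15 2-(methoxymethoxy)-3,5-bis(3-methylbut-2-en-1-yl)-4,6-bis(triisopropylsilyloxy)benzaldehyde
Conditions: NaH, MOMCl, DMF, 0 °C
Reagents that add atoms: chloromethyl methyl ether, COCCl
Why: Williamson-type O-alkylation of the sodium phenoxide caps O1, so that the aldehyde can accept an enolate without proton transfer and the later oxidation meets no free phenol.

Step 7
Reactants: 16 2-hydroxy-1-(4-hydroxyphenyl)ethan-1-one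
Product: 17 2-(methoxymethoxy)-1-[4-(methoxymethoxy)phenyl]ethan-1-one
Conditions: MOMCl, i-Pr2NEt, CH2Cl2, 0 °C → rt
Reagents that add atoms: chloromethyl methyl ether, COCCl
Why: Acetal protection of the phenol and the primary ketol hydroxyl with an amine base gives the ring B / C2–C3 building block with the future C3 oxygen in place, and both groups are released later by the same acid.

Step 8
Reactants: 17 2-(methoxymethoxy)-1-[4-(methoxymethoxy)phenyl]ethan-1-one; 15 2-(methoxymethoxy)-3,5-bis(3-methylbut-2-en-1-yl)-4,6-bis(triisopropylsilyloxy)benzaldehyde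
Product: 19 3-hydroxy-2-(methoxymethoxy)-3-[2-(methoxymethoxy)-3,5-bis(3-methylbut-2-en-1-yl)-4,6-bis(triisopropylsilyloxy)phenyl]-1-[4-(methoxymethoxy)phenyl]propan-1-one (mixture of racemic diastereomers), via lithium enolate 18 (not isolated)
Conditions: LiHMDS, THF, −78 °C; then 15, −78 °C; AcOH, −78 °C
Reagents that add atoms: none
Why: Aldol addition of a chelated α-alkoxy ketone lithium enolate to a non-enolisable aldehyde forms the C3–C4 bond; the two new stereocentres are left uncontrolled because steps 9 and 10 remove both, and the cold quench limits silyl transfer from O5 to the aldolate.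

Step 9
Reactants: 19 the aldol adduct of step 8, used crude
Product: 20 2-(methoxymethoxy)-1-[2-(methoxymethoxy)-3,5-bis(3-methylbut-2-en-1-yl)-4,6-bis(triisopropylsilyloxy)phenyl]-3-[4-(methoxymethoxy)phenyl]propane-1,3-dione (racemic)
Conditions: Dess–Martin periodinane, pyridine, CH2Cl2, 0 °C → rt
Reagents that add atoms: none
Why: Dess–Martin oxidation converts the β-hydroxy ketone into the 1,3-diketone under buffered conditions that should spare the ionisation-prone trioxygenated benzylic position, the acetals, the silyl ethers and the prenyl alkenes.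

Step 10
Reactants: 20 the 2-(methoxymethoxy)-1,3-diketone of step 9
Product: 22 3-hydroxy-2-(4-hydroxyphenyl)-6,8-bis(3-methylbut-2-en-1-yl)-5,7-bis(triisopropylsilyloxy)-4H-chromen-4-one, via hydroxydiketone 21 (not isolated)
Conditions: 2 M HCl, MeOH/THF (1:1), 40 °C
Reagents that add atoms: none
Why: Acid-catalysed acetal cleavage frees O1, the C3 oxygen and the ring B phenol, and the o-hydroxyaryl 1,3-diketone then cyclodehydrates to the chromen-4-one (the closing stage of a Baker–Venkataraman-type flavone synthesis), while the silyl ethers on O5 and O7 keep both prenyl groups from acid-induced chroman formation.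

Step 11
Reactants: 22 3-hydroxy-2-(4-hydroxyphenyl)-6,8-bis(3-methylbut-2-en-1-yl)-5,7-bis(triisopropylsilyloxy)-4H-chromen-4-one
Product: 23 6,8-diprenylkaempferol
Conditions: TBAF, AcOH, THF, 0 °C (Ar)
Reagents that add atoms: none
Why: Fluoride-mediated desilylation cleaves the two aryl silyl ethers, and the acetic acid buffer protonates the phenoxides at once so that the air-sensitive polyphenolic flavonol is not held under basic conditions.

Compound list

1 | 4-methylpent-3-enoic acid | CC(C)=CCC(=O)O | starting material
2 | ethyl 4-methylpent-3-enoate | CCOC(=O)CC=C(C)C | intermediate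
3 | lithium 1,1-dibromo-5-methylhexa-1,4-dien-2-olate | [Li+].[O-]C(CC=C(C)C)=C(Br)Br | intermediate
4 | lithium 5-methylhex-4-en-1-yn-1-olate | [Li+].[O-]C#CCC=C(C)C | intermediate
5 | 5-methyl-1-(triisopropylsilyloxy)hex-4-en-1-yne | CC(C)=CCC#CO[Si](C(C)C)(C(C)C)C(C)C | intermediate
6 | acetone | CC(C)=O | starting material
7 | ketene | C=C=O | intermediate
8 | 2-(3-methylbut-2-en-1-yl)-3-(triisopropylsilyloxy)cyclobut-2-en-1-one | CC(C)=CCC1=C(O[Si](C(C)C)(C(C)C)C(C)C)CC1=O | intermediate
9 | 2-(3-methylbut-2-en-1-yl)-3-(triisopropylsilyloxy)buta-1,3-dien-1-one (vinylketene) | O=C=C(CC=C(C)C)C(=C)O[Si](C(C)C)(C(C)C)C(C)C | intermediate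
10 | 2,4-bis(3-methylbut-2-en-1-yl)-3-(triisopropylsilyloxy)-4-[1-(triisopropylsilyloxy)ethenyl]cyclobut-2-en-1-one (racemic) | O=C1C(CC=C(C)C)=C(O[Si](C(C)C)(C(C)C)C(C)C)C1(CC=C(C)C)C(=C)O[Si](C(C)C)(C(C)C)C(C)C | intermediate
11 | (3E)-2,4-bis(3-methylbut-2-en-1-yl)-3,5-bis(triisopropylsilyloxy)hexa-1,3,5-trien-1-one (dienylketene, ketenyl and silyloxyvinyl groups cis) | O=C=C(CC=C(C)C)/C(O[Si](C(C)C)(C(C)C)C(C)C)=C(CC=C(C)C)\C(=C)O[Si](C(C)C)(C(C)C)C(C)C | intermediate
12 | 2,4-bis(3-methylbut-2-en-1-yl)-3,5-bis(triisopropylsilyloxy)cyclohexa-2,4-dien-1-one | O=C1CC(O[Si](C(C)C)(C(C)C)C(C)C)=C(CC=C(C)C)C(O[Si](C(C)C)(C(C)C)C(C)C)=C1CC=C(C)C | intermediate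
13 | 2,4-bis(3-methylbut-2-en-1-yl)-3,5-bis(triisopropylsilyloxy)phenol | CC(C)=CCc1c(O)cc(O[Si](C(C)C)(C(C)C)C(C)C)c(CC=C(C)C)c1O[Si](C(C)C)(C(C)C)C(C)C | intermediate
14 | 2-hydroxy-3,5-bis(3-methylbut-2-en-1-yl)-4,6-bis(triisopropylsilyloxy)benzaldehyde | O=Cc1c(O)c(CC=C(C)C)c(O[Si](C(C)C)(C(C)C)C(C)C)c(CC=C(C)C)c1O[Si](C(C)C)(C(C)C)C(C)C | intermediate
15 | 2-(methoxymethoxy)-3,5-bis(3-methylbut-2-en-1-yl)-4,6-bis(triisopropylsilyloxy)benzaldehyde | O=Cc1c(OCOC)c(CC=C(C)C)c(O[Si](C(C)C)(C(C)C)C(C)C)c(CC=C(C)C)c1O[Si](C(C)C)(C(C)C)C(C)C | intermediate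
16 | 2-hydroxy-1-(4-hydroxyphenyl)ethan-1-one | O=C(CO)c1ccc(O)cc1 | starting material
17 | 2-(methoxymethoxy)-1-[4-(methoxymethoxy)phenyl]ethan-1-one | COCOCC(=O)c1ccc(OCOC)cc1 | intermediate
18 | lithium (Z)-2-(methoxymethoxy)-1-[4-(methoxymethoxy)phenyl]ethen-1-olate | [Li+].[O-]/C(=C\OCOC)c1ccc(OCOC)cc1 | intermediate
19 | 3-hydroxy-2-(methoxymethoxy)-3-[2-(methoxymethoxy)-3,5-bis(3-methylbut-2-en-1-yl)-4,6-bis(triisopropylsilyloxy)phenyl]-1-[4-(methoxymethoxy)phenyl]propan-1-one (mixture of racemic diastereomers) | COCOC(C(O)c1c(OCOC)c(CC=C(C)C)c(O[Si](C(C)C)(C(C)C)C(C)C)c(CC=C(C)C)c1O[Si](C(C)C)(C(C)C)C(C)C)C(=O)c1ccc(OCOC)cc1 | intermediate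
20 | 2-(methoxymethoxy)-1-[2-(methoxymethoxy)-3,5-bis(3-methylbut-2-en-1-yl)-4,6-bis(triisopropylsilyloxy)phenyl]-3-[4-(methoxymethoxy)phenyl]propane-1,3-dione (racemic) | COCOC(C(=O)c1c(OCOC)c(CC=C(C)C)c(O[Si](C(C)C)(C(C)C)C(C)C)c(CC=C(C)C)c1O[Si](C(C)C)(C(C)C)C(C)C)C(=O)c1ccc(OCOC)cc1 | intermediate
21 | 2-hydroxy-1-[2-hydroxy-3,5-bis(3-methylbut-2-en-1-yl)-4,6-bis(triisopropylsilyloxy)phenyl]-3-(4-hydroxyphenyl)propane-1,3-dione (racemic) | OC(C(=O)c1ccc(O)cc1)C(=O)c1c(O)c(CC=C(C)C)c(O[Si](C(C)C)(C(C)C)C(C)C)c(CC=C(C)C)c1O[Si](C(C)C)(C(C)C)C(C)C | intermediate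
22 | 3-hydroxy-2-(4-hydroxyphenyl)-6,8-bis(3-methylbut-2-en-1-yl)-5,7-bis(triisopropylsilyloxy)-4H-chromen-4-one | CC(C)=CCc1c(O[Si](C(C)C)(C(C)C)C(C)C)c(CC=C(C)C)c2oc(-c3ccc(O)cc3)c(O)c(=O)c2c1O[Si](C(C)C)(C(C)C)C(C)C | intermediate
23 | 6,8-diprenylkaempferol, 3,5,7-trihydroxy-2-(4-hydroxyphenyl)-6,8-bis(3-methylbut-2-en-1-yl)-4H-chromen-4-one | CC(C)=CCc1c(O)c(CC=C(C)C)c2oc(-c3ccc(O)cc3)c(O)c(=O)c2c1O | target

Total step count: 11. Longest linear sequence: 10 steps (steps 1–6 and 8–11; step 7 is a one-step side branch).

Steps most likely to fail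

Step 4. The donor-substituted cyclobutenone may open too slowly below the temperature at which the silyloxyalkyne isomerises to a silylketene, and ketene intermediates may acylate the phenol as it forms. The fallback sets out from 8 and 5 and generates the vinylketene by light instead of heat (medium-pressure mercury lamp through Pyrex, benzene, room temperature), where the silyloxyalkyne is stable. The [2+2] adduct 10 is then isolated; this fallback makes no compound outside the list (F0). Heating 10 alone in dilute toluene at 110 °C should drive ring opening, electrocyclisation and tautomerisation with no free ketene left to attack the phenol. The route is rejoined at 13.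

Step 2. The β,γ-unsaturated ester may be deprotonated at its doubly activated α-position instead of adding LiCHBr2, with migration of the double bond into conjugation, or the carbenoid rearrangement may stay incomplete. The fallback sets out from 2 and reaches the same ynolate by oxidation of an acetylide. Reduction with DIBAL-H (CH2Cl2, −78 °C) should give 4-methylpent-3-enal F1. Corey–Fuchs olefination (CBr4, PPh3, CH2Cl2, 0 °C) should give 1,1-dibromo-5-methylhexa-1,4-diene F2. Two equivalents of n-BuLi (THF, −78 °C) should convert it into lithium 5-methylhex-4-en-1-yn-1-ide F3. Oxidation of this acetylide with lithium tert-butyl peroxide (t-BuOOH, LiHMDS, −78 → 0 °C) should give lithium ynolate 4, where the route is rejoined and silylation as in step 2 gives 5.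

Step 5. C–C bond formation at a carbon flanked by the bulky silyloxy group may be slow, which leaves time for silyl transfer to the transient benzylic magnesium alkoxide or for further reaction with formaldehyde. The fallback sets out from 13 and introduces the formyl group through an aryl anion instead of electrophilic substitution. Protection (NaH, MOMCl, DMF, 0 °C) should give 1-(methoxymethoxy)-2,4-bis(3-methylbut-2-en-1-yl)-3,5-bis(triisopropylsilyloxy)benzene F4. Directed ortho-metalation (s-BuLi, TMEDA, THF, −78 °C) at the position between the two oxygens should give the aryllithium, [2-(methoxymethoxy)-3,5-bis(3-methylbut-2-en-1-yl)-4,6-bis(triisopropylsilyloxy)phenyl]lithium F5. Quenching with DMF at −78 °C should give aldehyde 15 directly, where the route is rejoined and step 6 is no longer needed.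

Further compounds

F0 | step 4 | none | none
F1 | step 2 | 4-methylpent-3-enal | CC(C)=CCC=O
F2 | step 2 | 1,1-dibromo-5-methylhexa-1,4-diene | CC(C)=CCC=C(Br)Br
F3 | step 2 | lithium 5-methylhex-4-en-1-yn-1-ide | [Li]C#CCC=C(C)C
F4 | step 5 | 1-(methoxymethoxy)-2,4-bis(3-methylbut-2-en-1-yl)-3,5-bis(triisopropylsilyloxy)benzene | CC(C)=CCc1c(OCOC)cc(O[Si](C(C)C)(C(C)C)C(C)C)c(CC=C(C)C)c1O[Si](C(C)C)(C(C)C)C(C)C
F5 | step 5 | [2-(methoxymethoxy)-3,5-bis(3-methylbut-2-en-1-yl)-4,6-bis(triisopropylsilyloxy)phenyl]lithium | [Li]c1c(OCOC)c(CC=C(C)C)c(O[Si](C(C)C)(C(C)C)C(C)C)c(CC=C(C)C)c1O[Si](C(C)C)(C(C)C)C(C)C
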